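**Plan**

- Retrosynthesis: take off the C9 silyl ether; cut C5–C6 together with the lactone bond O6–C12 (one Ni/Cr event) to give an open-chain (Z)-alkenyl iodide / C6 aldehyde; take off the C8 ester; cut C7–C8 (indium Barbier reaction); cut the furanone bonds C2–C3 and C3–O (aldol, cyclodehydration).
- Forward: the 3(2H)-furanone (ring oxygen between C3 and C10) is built first on the C8–C10 unit of a chiral-pool lactone. The C6–C7–C11–C13 acrylate unit is then joined at C8. Last, an alkenyl-metal at C5 adds to the C6 aldehyde and the new C6 alkoxide closes the α-methylene-γ-lactone on C12.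
- Enabling feature: C5 is the vinylic CH of the (Z)-C4=C5 alkene whose cis partner is furanone carbon C3. The flat furanone ring and the Z geometry therefore turn C5 back toward the C10 side chain, so the nine-membered ring C3–C4–C5–C6–C7–C8–C9–C10–O (the ten-membered carbocycle C1–C10) can close. C6 is a carbinol carbon γ to the C12 ester carbonyl, so its alkoxide is placed for 5-exo lactonization.
- Stereochemistry: C9 and C10 come from 2-C-methyl-D-erythrono-1,4-lactone; C7 and C8 from the chelation-controlled, syn-selective allylindium addition; C6 from the ring closure; the Z C4=C5 bond from copper-catalysed anti-carbomagnesiation of propargyl alcohol.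

Key step: step 17

Remark: atom labels C1–C15 are the germacrane numbers of the target and are used for all intermediates; lactone 5 and aldehyde 16 are assumed to be catalogue compounds.

**Route**

Step 1
Reactants: 1 prop-2-yn-1-ol
Product: 3 (Z)-3-iodo-2-methylprop-2-en-1-ol, via chelated (Z)-alkenylmagnesium alkoxide 2 (not isolated)
Conditions: MeMgBr (2.5 equiv), CuI (10 mol%), THF/Et2O, −10 °C → rt; then I2, −78 → 0 °C; H2O
Reagents that add atoms: methylmagnesium bromide, C[Mg]Br; iodine, II
Why: Copper-catalysed anti-carbomagnesiation of the propargylic magnesium alkoxide puts methyl on C4 and magnesium on C5 cis to the CH2O group (five-membered chelate), and iodinolysis with retention gives the Z iodide that fixes the C4=C5 geometry.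

Step 2
Reactants: 3 (Z)-3-iodo-2-methylprop-2-en-1-ol
Product: 4 (Z)-3-iodo-2-methylprop-2-enal
Conditions: activated MnO2 (15 equiv), CH2Cl2, rt, dark; filtered through Celite and used at once
Reagents that add atoms: none
Why: Neutral heterogeneous allylic oxidation with MnO2 stops at the aldehyde and, in the dark and without storage, should leave the labile Z β-iodo enal unisomerized.

Step 3
Reactants: 5 2-C-methyl-D-erythrono-1,4-lactone
Product: 6 (3R,4R)-4-(tert-butyldimethylsilyloxy)-3-hydroxy-3-methyloxolan-2-one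
Conditions: TBSCl (1.1 equiv), imidazole, DMF, 0 °C → rt
Reagents that add atoms: tert-butyldimethylsilyl chloride, CC(C)(C)[Si](C)(C)Cl
Why: Silylation with TBSCl/imidazole should discriminate the secondary C9 hydroxyl from the hindered tertiary C10 hydroxyl next to the lactone carbonyl, and no stereocentre is touched.

Step 4
Reactants: 6 (3R,4R)-4-(tert-butyldimethylsilyloxy)-3-hydroxy-3-methyloxolan-2-one
Product: 7 (3R,4R)-4-(tert-butyldimethylsilyloxy)-2,3-dimethyloxolane-2,3-diol (anomer mixture)
Conditions: MeLi (2.2 equiv), THF, −78 °C; H2O quench at −78 °C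
Reagents that add atoms: methyllithium, [Li]C
Why: MeLi first deprotonates the C10 hydroxyl and then adds once to the lactone carbonyl (1,2-addition of an organolithium to a lactone); the dilithio hemiketal is stable at −78 °C, so the C1 methyl ketone with its new C2 methyl is set free only on work-up, as the lactol.

Step 5
Reactants: 7 (3R,4R)-4-(tert-butyldimethylsilyloxy)-2,3-dimethyloxolane-2,3-diol
Product: 8 (3R,4R)-4,5-bis(tert-butyldimethylsilyloxy)-3-hydroxy-3-methylpentan-2-one
Conditions: TBSCl (1.2 equiv), imidazole, DMAP (cat.), DMF, rt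
Reagents that add atoms: tert-butyldimethylsilyl chloride, CC(C)(C)[Si](C)(C)Cl
Why: The lactol is in ring–chain equilibrium with the hydroxy ketone, and silylation of the primary C8 hydroxyl of the open form drains the equilibrium to the acyclic methyl ketone.

Step 6
Reactants: 8 (3R,4R)-4,5-bis(tert-butyldimethylsilyloxy)-3-hydroxy-3-methylpentan-2-one; 4 (Z)-3-iodo-2-methylprop-2-enal
Product: 10 (1Z,6R,7R)-7,8-bis(tert-butyldimethylsilyloxy)-3,6-dihydroxy-1-iodo-2,6-dimethyloct-1-en-5-one (C3 epimers), via dilithium alkoxide enolate 9 (not isolated)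
Conditions: LDA (2.2 equiv), THF, −78 °C; then 4, −78 °C; H2O quench
Reagents that add atoms: none
Why: Two equivalents of LDA give the C10 alkoxide and the kinetic methyl enolate (C10 is quaternary, so C2 is the only enolizable site), which undergoes a directed aldol 1,2-addition to the enal; the new C3 carbinol forms as a mixture that step 7 erases.

Step 7
Reactants: 10 (1Z,6R,7R)-7,8-bis(tert-butyldimethylsilyloxy)-3,6-dihydroxy-1-iodo-2,6-dimethyloct-1-en-5-one
Product: 12 (2R)-2-[(1R)-1,2-bis(tert-butyldimethylsilyloxy)ethyl]-5-[(Z)-1-iodoprop-1-en-2-yl]-2-methylfuran-3(2H)-one, via enolised 1,3-diketone 11 (not isolated)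
Conditions: Dess–Martin periodinane, CH2Cl2, 0 °C → rt; silica plug; then TsOH·H2O (5 mol%), benzene, rt, dark
Reagents that add atoms: none
Why: Dess–Martin oxidation gives the enolized β-diketone, and mild acid closes the tertiary C10 hydroxyl onto the C3 carbonyl (5-exo-trig hemiketalization) and dehydrates to the 3(2H)-furanone (cyclodehydration of an α′-hydroxy 1,3-diketone), while the silyl ether on O9 blocks the six-membered dihydropyranone alternative.

Step 8
Reactants: 12 (2R)-2-[(1R)-1,2-bis(tert-butyldimethylsilyloxy)ethyl]-5-[(Z)-1-iodoprop-1-en-2-yl]-2-methylfuran-3(2H)-one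
Product: 13 (2R)-2-[(1R)-1-(tert-butyldimethylsilyloxy)-2-hydroxyethyl]-5-[(Z)-1-iodoprop-1-en-2-yl]-2-methylfuran-3(2H)-one
Conditions: HF·pyridine, pyridine, THF, 0 °C
Reagents that add atoms: none
Why: Buffered HF·pyridine should cleave the unhindered primary silyl ether much faster than the secondary one flanked by the quaternary C10 (selective desilylation).

Step 9
Reactants: 13 (2R)-2-[(1R)-1-(tert-butyldimethylsilyloxy)-2-hydroxyethyl]-5-[(Z)-1-iodoprop-1-en-2-yl]-2-methylfuran-3(2H)-one
Product: 14 (2S)-2-(tert-butyldimethylsilyloxy)-2-{(2R)-5-[(Z)-1-iodoprop-1-en-2-yl]-2-methyl-3-oxo-2,3-dihydrofuran-2-yl}acetaldehyde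
Conditions: Dess–Martin periodinane, NaHCO3, CH2Cl2, 0 °C → rt
Reagents that add atoms: none
Why: Buffered Dess–Martin oxidation should give the α-silyloxy C8 aldehyde without epimerizing C9 or touching the iodo dienone (the 2S label is only a change of CIP priority; the C9 arrangement is unchanged).

Step 10
Reactants: 15 methyl acrylate; 16 2-[(4-methoxybenzyl)oxy]acetaldehyde
Product: 17 methyl 3-hydroxy-4-[(4-methoxybenzyl)oxy]-2-methylidenebutanoate (racemic)
Conditions: DABCO (0.5 equiv), 1,4-dioxane/H2O (1:1), rt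
Reagents that add atoms: none
Why: Morita–Baylis–Hillman reaction, in which DABCO adds to the acrylate and the zwitterionic enolate attacks the aldehyde; the racemic carbinol centre is destroyed in step 11.

Step 11
Reactants: 17 methyl 3-hydroxy-4-[(4-methoxybenzyl)oxy]-2-methylidenebutanoate
Product: 18 methyl (2Z)-2-(bromomethyl)-4-[(4-methoxybenzyl)oxy]but-2-enoate
Conditions: NBS, Me2S, CH2Cl2, 0 °C → rt
Reagents that add atoms: N-bromosuccinimide, O=C1CCC(=O)N1Br
Why: Activation of the hydroxyl as an alkoxysulfonium salt and SN2′ attack of bromide give the rearranged primary allylic bromide as the thermodynamically preferred Z isomer (chain trans to the ester), the geometry that later becomes the C7/C8 syn relationship.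

Step 12
Reactants: 14 (2S)-2-(tert-butyldimethylsilyloxy)-2-{(2R)-5-[(Z)-1-iodoprop-1-en-2-yl]-2-methyl-3-oxo-2,3-dihydrofuran-2-yl}acetaldehyde; 18 methyl (2Z)-2-(bromomethyl)-4-[(4-methoxybenzyl)oxy]but-2-enoate
Product: 20 methyl (3S,4S,5R)-4,5-dihydroxy-5-{(2R)-5-[(Z)-1-iodoprop-1-en-2-yl]-2-methyl-3-oxo-2,3-dihydrofuran-2-yl}-3-{[(4-methoxybenzyl)oxy]methyl}-2-methylidenepentanoate, via free α-hydroxy aldehyde 19 (not isolated)
Conditions: 48% aq. HF, MeCN, 0 °C; NaHCO3 to pH 6–7; then 18 (1.5 equiv), indium powder (1.5 equiv), THF/H2O (1:1), rt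
Reagents that add atoms: none
Why: Aqueous HF frees the C9 hydroxyl, and the allylindium formed in water adds at its γ-carbon (Barbier reaction) through a chair transition state with indium chelated by the C9 hydroxyl and the C8 carbonyl; attack on the chelate face opposite C10 sets C8 (8,9-syn diol) and the Z allyl unit sets C7 (7,8-syn), in line with the known syn,syn outcome of such bromides with free α-hydroxy aldehydes.

Step 13
Reactants: 20 methyl (3S,4S,5R)-4,5-dihydroxy-5-{(2R)-5-[(Z)-1-iodoprop-1-en-2-yl]-2-methyl-3-oxo-2,3-dihydrofuran-2-yl}-3-{[(4-methoxybenzyl)oxy]methyl}-2-methylidenepentanoate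
Product: 21 the C8 3-methylbutanoate of 20 (C9 hydroxyl free)
Conditions: isovaleryl chloride (1.05 equiv), 2,4,6-collidine, CH2Cl2, −78 → −30 °C
Reagents that add atoms: 3-methylbutanoyl chloride, CC(C)CC(=O)Cl
Why: Kinetic acylation with an acid chloride and a hindered pyridine base at low temperature should select the C8 hydroxyl, because the C9 hydroxyl is flanked by the quaternary C10 (regioselective esterification).

Step 14
Reactants: 21 the C8 3-methylbutanoate of 20
Product: 22 the C9 tert-butyldimethylsilyl ether of 21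
Conditions: TBSOTf, 2,6-lutidine, CH2Cl2, −40 → 0 °C
Reagents that add atoms: tert-butyldimethylsilyl triflate, CC(C)(C)[Si](C)(C)OS(=O)(=O)C(F)(F)F
Why: The reactive silyl triflate caps the hindered C9 hydroxyl (silyl ether formation), so that it can neither form a lactol with the coming C6 aldehyde nor take part in acyl migration.

Step 15
Reactants: 22 the C9 tert-butyldimethylsilyl ether of 21
Product: 23 the C6 primary alcohol obtained from 22 by loss of the 4-methoxybenzyl group
Conditions: DDQ, CH2Cl2/pH 7 phosphate buffer (10:1), 0 °C; carried on without delay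
Reagents that add atoms: none
Why: Oxidative cleavage of the 4-methoxybenzyl ether with DDQ under buffered conditions frees the primary C6 hydroxyl without affecting silyl ether, esters or alkenyl iodide.

Step 16
Reactants: 23 the C6 primary alcohol
Product: 24 methyl (3R,4S,5R)-5-(tert-butyldimethylsilyloxy)-3-formyl-5-{(2R)-5-[(Z)-1-iodoprop-1-en-2-yl]-2-methyl-3-oxo-2,3-dihydrofuran-2-yl}-4-[(3-methylbutanoyl)oxy]-2-methylidenepentanoate
Conditions: Dess–Martin periodinane, NaHCO3, CH2Cl2, 0 °C; crude aldehyde used at once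
Reagents that add atoms: none
Why: Buffered Dess–Martin oxidation gives the α-branched β,γ-unsaturated C6 aldehyde under non-basic conditions, so C7 should not epimerize and the C11=C13 bond should not move into conjugation (the 3R label is only a change of CIP priority; the C7 arrangement is unchanged).

Step 17
Reactants: 24 the (Z)-alkenyl iodide C6 aldehyde
Product: 26 9-O-(tert-butyldimethylsilyl)lobatin B (6R,7S,8S,9R,10R; 4Z), via macrocyclic C6 hydroxy methyl ester 25 (not isolated)
Conditions: CrCl2 (10 equiv), NiCl2 (0.1 equiv), degassed DMSO (0.003 M, slow addition of 24), rt; aq. work-up; then PPTS (0.2 equiv), benzene, rt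
Reagents that add atoms: none
Why: NiCl2 is reduced by CrCl2 to zerovalent nickel, which inserts into the C5–I bond with retention of the Z geometry and passes the alkenyl group to trivalent chromium; the alkenylchromium adds only to the C6 aldehyde (ketone, esters, acrylate and silyl ether are tolerated), and the C6 oxygen then acylates on the C12 methyl ester. The closest known reaction type is the intramolecular Nozaki–Hiyama–Kishi closure of alkenyl iodide aldehydes to medium rings bridged by a 2,5-disubstituted five-membered cyclic ether (11-oxabicyclo[6.2.1]undecanes), joined to the familiar lactonization of γ-hydroxy α-methylene esters. Two rings close: the nine-membered ring C3–C4–C5–C6–C7–C8–C9–C10–O (and with it the ten-membered carbocycle C1–C10) by 9-exo-trig 1,2-addition, then the γ-lactone O–C6–C7–C11–C12 by 5-exo-trig acyl substitution with loss of methanol. The new stereocentre C6 is controlled by C7 and by the ring being formed: in the closing transition state the bulky O–Cr unit and the C7 acrylate should both take peripheral (pseudo-equatorial) positions with H6 and H7 antiperiplanar, which gives the 6R alcohol and so the trans-fused lactone. The step needs chemoselectivity for the aldehyde, no epimerization at C7 (the medium is neutral), retention of the Z alkene (only the Z alkenyl-metal can reach C6, which the flat furanone and the cis C3/C5 relationship secure) and ring closure over oligomerization (high dilution, slow addition).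

Step 18
Reactants: 26 9-O-(tert-butyldimethylsilyl)lobatin B
Product: 27 lobatin B
Conditions: HF·pyridine, THF, 0 °C → rt
Reagents that add atoms: none
Why: Fluoride-mediated desilylation under mildly acidic conditions frees the C9 hydroxyl without acyl migration from O8 or conjugate addition to the α-methylene lactone.

**Compound list**

1 | prop-2-yn-1-ol | C#CCO | starting material
2 | (Z)-[3-(bromomagnesiooxy)-2-methylprop-1-en-1-yl]magnesium bromide | Br[Mg]/C=C(/C)CO[Mg]Br | intermediate
3 | (Z)-3-iodo-2-methylprop-2-en-1-ol | I/C=C(/C)CO | intermediate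
4 | (Z)-3-iodo-2-methylprop-2-enal | I/C=C(/C)C=O | intermediate
5 | 2-C-methyl-D-erythrono-1,4-lactone, (3R,4R)-3,4-dihydroxy-3-methyloxolan-2-one | O=C1[C@](C)(O)[C@H](O)CO1 | starting material
6 | (3R,4R)-4-(tert-butyldimethylsilyloxy)-3-hydroxy-3-methyloxolan-2-one | O=C1[C@](C)(O)[C@H](O[Si](C)(C)C(C)(C)C)CO1 | intermediate
7 | (3R,4R)-4-(tert-butyldimethylsilyloxy)-2,3-dimethyloxolane-2,3-diol (anomer mixture) | CC1(O)[C@](C)(O)[C@H](O[Si](C)(C)C(C)(C)C)CO1 | intermediate
8 | (3R,4R)-4,5-bis(tert-butyldimethylsilyloxy)-3-hydroxy-3-methylpentan-2-one | CC(=O)[C@](C)(O)[C@H](O[Si](C)(C)C(C)(C)C)CO[Si](C)(C)C(C)(C)C | intermediate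
9 | dilithium alkoxide enolate of 8 | C=C(O[Li])[C@](C)(O[Li])[C@H](O[Si](C)(C)C(C)(C)C)CO[Si](C)(C)C(C)(C)C | intermediate
10 | (1Z,6R,7R)-7,8-bis(tert-butyldimethylsilyloxy)-3,6-dihydroxy-1-iodo-2,6-dimethyloct-1-en-5-one (C3 epimers) | I/C=C(/C)C(O)CC(=O)[C@](C)(O)[C@H](O[Si](C)(C)C(C)(C)C)CO[Si](C)(C)C(C)(C)C | intermediate
11 | (1Z,6R,7R)-7,8-bis(tert-butyldimethylsilyloxy)-6-hydroxy-1-iodo-2,6-dimethyloct-1-ene-3,5-dione (drawn as diketone) | I/C=C(/C)C(=O)CC(=O)[C@](C)(O)[C@H](O[Si](C)(C)C(C)(C)C)CO[Si](C)(C)C(C)(C)C | intermediate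
12 | (2R)-2-[(1R)-1,2-bis(tert-butyldimethylsilyloxy)ethyl]-5-[(Z)-1-iodoprop-1-en-2-yl]-2-methylfuran-3(2H)-one | I/C=C(/C)C1=CC(=O)[C@](C)(O1)[C@H](O[Si](C)(C)C(C)(C)C)CO[Si](C)(C)C(C)(C)C | intermediate
13 | (2R)-2-[(1R)-1-(tert-butyldimethylsilyloxy)-2-hydroxyethyl]-5-[(Z)-1-iodoprop-1-en-2-yl]-2-methylfuran-3(2H)-one | I/C=C(/C)C1=CC(=O)[C@](C)(O1)[C@H](O[Si](C)(C)C(C)(C)C)CO | intermediate
14 | (2S)-2-(tert-butyldimethylsilyloxy)-2-{(2R)-5-[(Z)-1-iodoprop-1-en-2-yl]-2-methyl-3-oxo-2,3-dihydrofuran-2-yl}acetaldehyde | I/C=C(/C)C1=CC(=O)[C@](C)(O1)[C@H](O[Si](C)(C)C(C)(C)C)C=O | intermediate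
15 | methyl acrylate | C=CC(=O)OC | starting material
16 | 2-[(4-methoxybenzyl)oxy]acetaldehyde | COc1ccc(COCC=O)cc1 | starting material
17 | methyl 3-hydroxy-4-[(4-methoxybenzyl)oxy]-2-methylidenebutanoate (racemic) | COC(=O)C(=C)C(O)COCc1ccc(OC)cc1 | intermediate
18 | methyl (2Z)-2-(bromomethyl)-4-[(4-methoxybenzyl)oxy]but-2-enoate | COC(=O)/C(CBr)=C/COCc1ccc(OC)cc1 | intermediate
19 | (2S)-2-hydroxy-2-{(2R)-5-[(Z)-1-iodoprop-1-en-2-yl]-2-methyl-3-oxo-2,3-dihydrofuran-2-yl}acetaldehyde | I/C=C(/C)C1=CC(=O)[C@](C)(O1)[C@H](O)C=O | intermediate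
20 | methyl (3S,4S,5R)-4,5-dihydroxy-5-{(2R)-5-[(Z)-1-iodoprop-1-en-2-yl]-2-methyl-3-oxo-2,3-dihydrofuran-2-yl}-3-{[(4-methoxybenzyl)oxy]methyl}-2-methylidenepentanoate (7S,8S,9R,10R) | I/C=C(/C)C1=CC(=O)[C@](C)(O1)[C@H](O)[C@@H](O)[C@@H](C(=C)C(=O)OC)COCc1ccc(OC)cc1 | intermediate
21 | C8 3-methylbutanoate of 20 (7S,8S,9R,10R; C9 hydroxyl free) | I/C=C(/C)C1=CC(=O)[C@](C)(O1)[C@H](O)[C@@H](OC(=O)CC(C)C)[C@@H](C(=C)C(=O)OC)COCc1ccc(OC)cc1 | intermediate
22 | C9 tert-butyldimethylsilyl ether of 21 (7S,8S,9R,10R) | I/C=C(/C)C1=CC(=O)[C@](C)(O1)[C@H](O[Si](C)(C)C(C)(C)C)[C@@H](OC(=O)CC(C)C)[C@@H](C(=C)C(=O)OC)COCc1ccc(OC)cc1 | intermediate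
23 | methyl (3S,4S,5R)-5-(tert-butyldimethylsilyloxy)-3-(hydroxymethyl)-5-{(2R)-5-[(Z)-1-iodoprop-1-en-2-yl]-2-methyl-3-oxo-2,3-dihydrofuran-2-yl}-4-[(3-methylbutanoyl)oxy]-2-methylidenepentanoate | I/C=C(/C)C1=CC(=O)[C@](C)(O1)[C@H](O[Si](C)(C)C(C)(C)C)[C@@H](OC(=O)CC(C)C)[C@@H](C(=C)C(=O)OC)CO | intermediate
24 | methyl (3R,4S,5R)-5-(tert-butyldimethylsilyloxy)-3-formyl-5-{(2R)-5-[(Z)-1-iodoprop-1-en-2-yl]-2-methyl-3-oxo-2,3-dihydrofuran-2-yl}-4-[(3-methylbutanoyl)oxy]-2-methylidenepentanoate | I/C=C(/C)C1=CC(=O)[C@](C)(O1)[C@H](O[Si](C)(C)C(C)(C)C)[C@@H](OC(=O)CC(C)C)[C@@H](C(=C)C(=O)OC)C=O | intermediate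
25 | macrocyclic hydroxy ester: methyl 2-[(6R,7S,8S,9R,10R,4Z)-9-(tert-butyldimethylsilyloxy)-6-hydroxy-4,10-dimethyl-8-(3-methylbutanoyloxy)-1-oxo-3,10-epoxycyclodeca-2,4-dien-7-yl]acrylate (germacrane numbering) | COC(=O)C(=C)[C@H]1[C@H](O)/C=C(/C)C2=CC(=O)[C@](C)(O2)[C@H](O[Si](C)(C)C(C)(C)C)[C@H]1OC(=O)CC(C)C | intermediate
26 | 9-O-(tert-butyldimethylsilyl)lobatin B (6R,7S,8S,9R,10R; 4Z) | C=C1C(=O)O[C@@H]2/C=C(/C)C3=CC(=O)[C@](C)(O3)[C@H](O[Si](C)(C)C(C)(C)C)[C@@H](OC(=O)CC(C)C)[C@@H]12 | intermediate
27 | lobatin B (6R,7S,8S,9R,10R; 4Z) | C=C1C(=O)O[C@@H]2/C=C(/C)C3=CC(=O)[C@](C)(O3)[C@H](O)[C@@H](OC(=O)CC(C)C)[C@@H]12 | target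

**Step count**

Total: 18 steps. Longest linear sequence: 14 steps (5 → 27 through steps 3–9 and 12–18); the iodo enal 4 (steps 1–2) and the bromide 18 (steps 10–11) are side branches.

**Steps most likely to fail**

1. Step 17. The ring closure may show poor facial selectivity at the C6 aldehyde, so that the C6-epimeric alcohol (cis to the C7 acrylate) forms in place of, or beside, the 6R alcohol. The fallback corrects the centre after the C–C bond is made. It sets out from 24: the Ni/Cr coupling is run as before but worked up under neutral conditions without the PPTS stage, and the C6-epimeric macrocyclic hydroxy ester F1 is isolated. A Mitsunobu reaction (chloroacetic acid, PPh3, DIAD, toluene, 0 °C) inverts the activated allylic C6 centre and gives the 6R chloroacetate F2. Thiourea and NaHCO3 in ethanol remove the chloroacetyl group selectively in the presence of the isovalerate, and the route is rejoined at 25, which PPTS closes to 26.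

2. Step 13. The acid chloride may fail to distinguish O8 from O9, or the ester may migrate between the two syn hydroxyls. The fallback replaces steric discrimination by a tin-acetal template. It sets out from 20: Bu2Sn(OMe)2 in CH2Cl2 at rt, with evaporation of the methanol, gives the 8,9-O-dibutylstannylene acetal F3. In such acetals the oxygen on the less hindered carbon is the activated one, so isovaleryl chloride at 0 °C should acylate O8 only, and the route is rejoined at 21.

3. Step 7. The Z β-iodo enone may isomerize to the E isomer during oxidation and acid-mediated cyclodehydration, and an E iodide cannot close the ring in step 17. The fallback builds the furanone without an acid step and without a β-iodo enone intermediate. It sets out from 4 and 6: Colvin homologation of 4 (TMSCHN2, LDA, THF, −78 → 0 °C) gives the enyne (Z)-1-iodo-2-methylbut-1-en-3-yne F4. Its lithium acetylide (LDA, THF, −78 °C, 2.2 equiv) adds once to lactone 6 and gives, after work-up, the α′-hydroxy ynone F5 (in equilibrium with its lactol). A 5-endo-dig oxa-Michael closure of the tertiary C10 hydroxyl onto C3 (K2CO3 cat., MeOH, 0 °C) then gives the furanone with the C8 hydroxyl free, so the route is rejoined at 13 and steps 4–8 are bypassed.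

**Further compounds**

F1 | step 17 | C6-epimeric (6S) macrocyclic hydroxy methyl ester | COC(=O)C(=C)[C@H]1[C@@H](O)/C=C(/C)C2=CC(=O)[C@](C)(O2)[C@H](O[Si](C)(C)C(C)(C)C)[C@H]1OC(=O)CC(C)C
F2 | step 17 | (6R) C6 chloroacetate of the macrocyclic methyl ester | COC(=O)C(=C)[C@H]1[C@H](OC(=O)CCl)/C=C(/C)C2=CC(=O)[C@](C)(O2)[C@H](O[Si](C)(C)C(C)(C)C)[C@H]1OC(=O)CC(C)C
F3 | step 13 | 8,9-O-dibutylstannylene acetal of 20 | I/C=C(/C)C1=CC(=O)[C@](C)(O1)[C@@H]1O[Sn](CCCC)(CCCC)O[C@H]1[C@@H](C(=C)C(=O)OC)COCc1ccc(OC)cc1
F4 | step 7 | (Z)-1-iodo-2-methylbut-1-en-3-yne | I/C=C(/C)C#C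
F5 | step 7 | (1Z,6R,7R)-7-(tert-butyldimethylsilyloxy)-6,8-dihydroxy-1-iodo-2,6-dimethyloct-1-en-3-yn-5-one (open form of the lactol) | I/C=C(/C)C#CC(=O)[C@](C)(O)[C@H](O[Si](C)(C)C(C)(C)C)CO
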